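Count in substrate units: one side product holds two of them, and one of the two was target. Follow a single unit. With coupling partner it becomes target or isomer of the product, and a target can then take another substrate into side product.

| flask | substrate | gas | remark | time |
|---|---|---|---|---|
| Friday's | 0.75 M | 200 mM (held) | run made earlier |  |
| Monday's | 1.1 M | 200 mM (held) | run made earlier |  |
| flask | 1.5 M | 200 mM (held) |  | 10 min |

| run | time / min | isomer of the product / % | target / % |
|---|---|---|---|
| Friday's | 0.667 | 41.5 | 47.8 |
| Friday's | 1.33 | 43.1 | 47.4 |
| Friday's | 2.50 | 43.0 | 46.0 |
| Friday's | 4.00 | 44.0 | 44.8 |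
| Friday's | 8.00 | 46.6 | 41.1 |
| Monday's | 1.50 | 40.6 | 46.2 |
| Monday's | 3.00 | 39.6 | 45.7 |
| Monday's | 5.00 | 39.3 | 46.2 |
| Monday's | 6.00 | 39.4 | 45.7 |
| Monday's | 8.00 | 38.7 | 45.8 |

(readings scatter by 0.5 percentage points)

- percent here means substrate units held: one side product counts as two
- what is said of target includes crystals
- crystals is a solid; its amount is given per volume of the solution
- at the start none of coupling partner is dissolved
- the analysis behind the earlier runs scatters by 0.5 percentage points, standard deviation
- what may be going on: substrate + target -> side product; substrate + coupling partner <-> target; crystals <-> target; substrate + coupling partner <-> isomer of the product; gas <-> coupling partner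

- ratio of isomer of the product to target at 2.0 s
- ratio of isomer of the product to target at 40 s
- ratio of isomer of the product to target at 10 min

My bracket is for the ratio at 40 s. Let x be the fraction that the first reading of a run misses from target plus isomer, and count it as side product. Put the target back that x consumed, and you get s, the isomer made per target made, an apparent selectivity factor:

s = isomer / (target + x/2)

Friday's first reading gives x = 10.7% and s = 0.781, a reading with its scatter. Hold s for the new flask, and x then gives the ratio:

g = (1 − x/2) / (1 + s)
ratio = s·g / (g − x/2)

With x at zero, the floor is s itself. Monday's first reading gives x = 13.2%, more than Friday's, and the new flask is charged with more substrate than Monday's, so I take this x as the least to expect, which lifts the floor to 0.893.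

For the ceiling, scale x in proportion to the charge, to 18.0%. That is generous, since x grew less than the charge from Friday to Monday. The ceiling is 0.948.

The forecast says 0.81, 0.9 and 0.77, on the ground that “The side-product share scales with concentration”. Its 0.9 lies inside my bracket.

The flask gives 0.736, 0.904 and 0.683, so the forecast holds and 0.904 lies inside the bracket. If you want target, wait: at 10.0 min the flask holds 48.5% target with crystals counted, the crystals being 47.3% of the charge, against 33.1% isomer. With the 16.5% side product at 1.00 min, s gives 40.2% isomer, and the flask holds 39.0%.

    substrate + target → side product (k = 0.0846 L mol⁻¹ s⁻¹)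
    substrate + coupling partner ⇌ target (K = 8.30 L mol⁻¹, k = 0.698 L mol⁻¹ s⁻¹)
    crystals ⇌ target, rate k3*(cs3 - [target]) while solid is left; crystals form when [target] > cs3 (solubility = 17.0 mM, k = 0.343 s⁻¹)
    substrate + coupling partner ⇌ isomer of the product (K = 200 L mol⁻¹, k = 0.440 L mol⁻¹ s⁻¹)
    gas ⇌ coupling partner, rate k5*(csat - [coupling partner]) (kL = 0.378 s⁻¹)

Now take the neighbour flask with 0.90 M substrate, using its 12.6% side product from 10.0 min as x. The same s gives an estimated ratio of 0.887 for 40 s. The computed value is 0.882.

The earlier runs and the new flask come from a simulation for an exercise, and the scatter is random.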